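3 questions stand on this flask, and none is answered by running a model before the readings have been read.

| flask | Z | X | remark | time |
|---|---|---|---|---|
| north-east | 0.12 M | 0.50 M | run made earlier |  |
| east | 0.50 M | 0.50 M | run made earlier |  |
| flask | 0.25 M | 0.500 M |  | 40 h |

| run | time / h | J / % | L / % | Z / % |
|---|---|---|---|---|
| north-east | 2.00 | 72 | 28 | 0 |
| north-east | 6.00 | 73 | 27 | 0 |
| north-east | 12.0 | 72 | 27 | 0 |
| north-east | 20.0 | 69 | 26 | 0 |
| north-east | 25.0 | 69 | 28 | 0 |
| north-east | 30.0 | 72 | 25 | 0 |
| east | 2.00 | 99 | 0 | 0 |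
| east | 6.00 | 99 | 0 | 0 |
| east | 12.0 | 101 | 0 | 1 |
| east | 20.0 | 101 | 0 | 3 |
| east | 25.0 | 99 | 1 | 1 |
| east | 30.0 | 103 | 1 | 0 |

(standard deviation of a reading: 2 percentage points)

1. equivalents of X to Z, everything else as given, that leave most J at 40 h
2. the amount of J then, in percent of the Z charged
3. the amount of J with the amounts as given



What does the north-east run show? Z reads 0% at 2.00 h. J and L then stay flat within the scatter.

Flat could mean slow. Why not? L reached 28% inside 2.00 h, yet it stops while free X reads 0.349 M at 12.0 h. I read a balance, J + X ⇌ L: thermodynamic control.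

What do you carry? The balance level c_bal, the free X at which J and L stand equal. Equal shares are the zero of the scale, and cL/cJ = cX/c_bal. The reading gives c_bal = 0.930 M.

And this flask? At two equivalents, if Z converts as in the north-east run, where it reads 0%, cX equals cJ. So cL = cJ²/c_bal, and cJ + cL = cA. That gives J 81.9%, with cX at 0.205 M, under c_bal.

Which charge is best? I say one equivalent. Less leaves Z unconverted, more feeds L. The east run, with equal charges, reads L 0% and J 101% at 12.0 h.

Where is the weak spot? The time. J and L sum to 100% at first and 97.0% last, so a slow drain may hide in the scatter.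

The forecast gives 1 equiv, 98% and 81%, and reads the flat stretch as “an equilibrium, J + X ⇌ L, rather than slow kinetics”.

The flask gives 1.00 equiv, 99.9% and 79.7%.

    X + J ⇌ L (K = 1.10 L mol⁻¹, k = 2.63 L mol⁻¹ min⁻¹)
    Z + X → J (k = 1.68 L mol⁻¹ min⁻¹)
    L → D (k = 6.65 × 10⁻⁵ min⁻¹)

With the return of L to X + J struck out, J in this flask at 40.0 h falls from 79.7% to 0.0466%. The loss to D is not the reason for J's level in this flask: without it J is 81.7%. In the flask, free X of 0.199 M over c_bal gives L to J of 0.214, and the flask holds 0.219.

In the neighbour charged with 2.0 M of X, free X stands at 1.50 M or more, above c_bal, so I expect L to J of about 1.61 or above. That neighbour holds 57.4% L and 33.0% J at 40.0 h, a ratio of 1.74.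

The earlier runs and the new flask are calculated on assumed constants; the scatter is artificial.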